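**Strategy**

Rhodisin is cut at the C4–C8 bond into two copies of one benzylated epigallocatechin gallate, one of them oxidised at C4. The upper pyran ring (O1, C2, C3, C4, C4a, C8a) carries vicinal oxygens: ring O1 on benzylic C2 and the gallate oxygen on C3. These can trade carbons through an aryloxiranium ion, so the ring is made from a 2,3-dihydrobenzofuran (O1, C3, C4, C4a, C8a) bearing C2 as an exocyclic carbinol. In the key step O1 migrates to C2 while gallate enters at C3, with inversion at both centres: ring expansion, ester installation and the 2,3-cis pair in one operation. The precursor is a syn aryl(dihydrobenzofuranyl)methanol from a dynamic kinetic ketone reduction.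

Key step: step 5

Remark: compounds 1, 3 and 8 are taken as commercial; compound 11 serves as both halves of the dimer (in step 7 it is the nucleophile, used in excess, and the surplus is recovered).

**Route**

Step 1
Reactants: 1 methyl 3,4,5-tris(benzyloxy)benzoate
Product: 2 2-[dimethyl(oxo)-λ6-sulfanylidene]-1-[3,4,5-tris(benzyloxy)phenyl]ethan-1-one (β-keto sulfoxonium ylide)
Conditions: Me3S(O)I, KOtBu, THF, reflux; then 1, reflux
Reagents that add atoms: trimethylsulfoxonium iodide, C[S+](C)(C)=O.[I-]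
Why: Acylation of dimethylsulfoxonium methylide (Corey–Chaykovsky reagent acting as a carbon nucleophile) by the methyl ester, followed by proton transfer, should give the carbonyl-stabilised ylide, which does not react with a second ester; benzyl ethers are inert and no stereocentre is formed.

Step 2
Reactants: 3 3,5-bis(benzyloxy)phenol
Product: 4 2-[(dimethylamino)methyl]-3,5-bis(benzyloxy)phenol
Conditions: Eschenmoser's salt (1.0 equiv), K2CO3, CH2Cl2, 0 °C → rt
Reagents that add atoms: N,N-dimethylmethyleneiminium iodide, C=[N+](C)C.[I-]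
Why: Phenolic Mannich reaction in which the iminium ion should attack the position ortho to the free hydroxyl (hydrogen-bond directed, and less hindered than the position between the two benzyloxy groups), one equivalent at low temperature limiting double aminomethylation; no stereocentre.

Step 3
Reactants: 4 2-[(dimethylamino)methyl]-3,5-bis(benzyloxy)phenol; 2 β-keto sulfoxonium ylide
Product: 6 rac-[4,6-bis(benzyloxy)-2,3-dihydro-1-benzofuran-2-yl][3,4,5-tris(benzyloxy)phenyl]methanone, via o-quinone methide 5 (not isolated)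
Conditions: 2 (1.3 equiv), slow addition of 4, DMF, 90 °C, N2 stream
Reagents that add atoms: none
Why: Thermal loss of dimethylamine from the electron-rich Mannich base should give o-quinone methide 5, the ylide carbon adds to its methylene terminus (conjugate addition restoring aromaticity) and the phenoxide displaces dimethyl sulfoxide in a 5-exo-tet closure (formal [4+1] annulation); the one stereocentre forms racemic and stays epimerisable α to the ketone, which step 4 uses.

Step 4
Reactants: 6 rac-[4,6-bis(benzyloxy)-2,3-dihydro-1-benzofuran-2-yl][3,4,5-tris(benzyloxy)phenyl]methanone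
Product: 7 (S)-[(2S)-4,6-bis(benzyloxy)-2,3-dihydro-1-benzofuran-2-yl][3,4,5-tris(benzyloxy)phenyl]methanol (syn)
Conditions: RuCl(p-cymene)[(R,R)-TsDPEN] (2 mol %), HCO2H/DBU (1:1), MeCN, 40 °C
Reagents that add atoms: none
Why: Noyori–Ikariya asymmetric transfer hydrogenation with dynamic kinetic resolution: DBU should equilibrate the α-aryloxy ketone enantiomers through the enolate, the (R,R)-catalyst fixes the carbinol as S through its aryl/arene CH–π facial preference, and the (S)-ketone should react faster because hydride then arrives anti to the ring C–O bond (polar Felkin–Anh), giving the syn (S,S) alcohol.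

Step 5
Reactants: 7 (S)-[(2S)-4,6-bis(benzyloxy)-2,3-dihydro-1-benzofuran-2-yl][3,4,5-tris(benzyloxy)phenyl]methanol; 8 3,4,5-tris(benzyloxy)benzoic acid
Product: 11 (2R,3R)-5,7-bis(benzyloxy)-2-[3,4,5-tris(benzyloxy)phenyl]chroman-3-yl 3,4,5-tris(benzyloxy)benzoate (octa-O-benzyl-epigallocatechin gallate), via benzylic mesylate 9 (not isolated), via benzylic gallate 10 (not isolated)
Conditions: Ms2O, iPr2NEt, CH2Cl2, −40 °C; then 8 (4 equiv), Zn(OTf)2 (1 equiv), −40 → 40 °C
Reagents that add atoms: none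
Why: Ms2O converts the benzylic alcohol into mesylate 9, which should ionise with anchimeric assistance: ring oxygen O1 attacks the benzylic carbon from the rear (3-exo-tet, inversion) to give a bicyclic aryloxiranium ion, and zinc-bound gallate opens this ion at the former ring carbon C2 of the dihydrobenzofuran (inversion), so the old O1–C bond is lost and the six-membered ring O1–C2–C3–C4–C4a–C8a results by ring expansion. The closest known reaction type is the zinc-carboxylate-mediated ring expansion of tetrahydrofuran-2-ylcarbinyl sulfonates to 3-acyloxytetrahydropyrans through bicyclic oxiranium ions, here applied to an aryl ether oxygen. Gallate that instead opens the ion at the benzylic carbon gives the five-membered benzylic ester 10 with net retention; this ester should re-ionise through the same ion under Zn(OTf)2, whereas the non-benzylic chroman ester 11 cannot, so material funnels to the less strained six-membered ring. Both new stereocentres are set stereospecifically by the two centres of 7: S at the carbinol becomes 2R by rear entry of O1 and S at the ring carbon becomes 3R by rear entry of gallate, which is why the syn alcohol gives the 2,3-cis flavan. The step needs opening at C3 and no free benzylic cation (which would give the 2,3-trans isomer or eliminate to a 2-benzylbenzofuran); thermodynamic control, a chloride-free medium, low temperature and the modest cation stabilisation by the 3,4,5-tris(benzyloxy)phenyl group (its 4-oxygen is twisted out of conjugation) are meant to secure this.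

Step 6
Reactants: 11 octa-O-benzyl-epigallocatechin gallate
Product: 12 4β-(2-ethoxyethoxy)-octa-O-benzyl-epigallocatechin gallate (2,3-cis, 3,4-trans)
Conditions: DDQ (2 equiv), 2-ethoxyethanol (5 equiv), CH2Cl2, rt
Reagents that add atoms: 2-ethoxyethanol, CCOCCO
Why: Oxidative benzylic etherification: DDQ should abstract hydride from C4, the benzylic C–H ortho and para to ring A alkoxy groups, and the alcohol captures the quinone-methide-type cation trans to the 3-O-galloyl group; C2 and C3 are untouched.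

Step 7
Reactants: 12 4β-(2-ethoxyethoxy)-octa-O-benzyl-epigallocatechin gallate; 11 octa-O-benzyl-epigallocatechin gallate (3 equiv)
Product: 13 hexadeca-O-benzylrhodisin (upper unit 2R,3R,4R; lower unit 2R,3R; 4β→8 bond)
Conditions: TMSOTf (0.2 equiv), CH2Cl2, −78 °C; Et3N quench
Reagents that add atoms: none
Why: Lewis-acid ionisation of the C4 ether regenerates the C4 cation, which should undergo Friedel–Crafts attack by C8 of 11 (the most nucleophilic ring A position) on the β face, anti to the axial 3-O-galloyl group that shields the α face by carbonyl participation, so the 3,4-trans 4β→8 bond forms; the excess of 11 suppresses oligomers.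

Step 8
Reactants: 13 hexadeca-O-benzylrhodisin
Product: 14 rhodisin
Conditions: H2 (1 atm), Pd(OH)2/C, THF–MeOH–H2O, rt
Reagents that add atoms: none
Why: Hydrogenolysis of all sixteen benzyl ethers over Pd(OH)2/C under neutral conditions should leave the two gallate esters, the interflavan bond and the five stereocentres untouched.

**Compound list**

1 | methyl 3,4,5-tris(benzyloxy)benzoate | COC(=O)c1cc(OCc2ccccc2)c(OCc2ccccc2)c(OCc2ccccc2)c1 | starting material
2 | 2-[dimethyl(oxo)-λ6-sulfanylidene]-1-[3,4,5-tris(benzyloxy)phenyl]ethan-1-one | CS(C)(=O)=CC(=O)c1cc(OCc2ccccc2)c(OCc2ccccc2)c(OCc2ccccc2)c1 | intermediate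
3 | 3,5-bis(benzyloxy)phenol | Oc1cc(OCc2ccccc2)cc(OCc2ccccc2)c1 | starting material
4 | 2-[(dimethylamino)methyl]-3,5-bis(benzyloxy)phenol | CN(C)Cc1c(O)cc(OCc2ccccc2)cc1OCc1ccccc1 | intermediate
5 | 3,5-bis(benzyloxy)-6-methylidenecyclohexa-2,4-dien-1-one (o-quinone methide, not isolated, step 3) | C=C1C(=O)C=C(OCc2ccccc2)C=C1OCc1ccccc1 | intermediate
6 | rac-[4,6-bis(benzyloxy)-2,3-dihydro-1-benzofuran-2-yl][3,4,5-tris(benzyloxy)phenyl]methanone | O=C(c1cc(OCc2ccccc2)c(OCc2ccccc2)c(OCc2ccccc2)c1)C1Cc2c(OCc3ccccc3)cc(OCc3ccccc3)cc2O1 | intermediate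
7 | (S)-[(2S)-4,6-bis(benzyloxy)-2,3-dihydro-1-benzofuran-2-yl][3,4,5-tris(benzyloxy)phenyl]methanol | O[C@@H](c1cc(OCc2ccccc2)c(OCc2ccccc2)c(OCc2ccccc2)c1)[C@@H]1Cc2c(OCc3ccccc3)cc(OCc3ccccc3)cc2O1 | intermediate
8 | 3,4,5-tris(benzyloxy)benzoic acid | OC(=O)c1cc(OCc2ccccc2)c(OCc2ccccc2)c(OCc2ccccc2)c1 | starting material
9 | (S)-[(2S)-4,6-bis(benzyloxy)-2,3-dihydro-1-benzofuran-2-yl][3,4,5-tris(benzyloxy)phenyl]methyl methanesulfonate (not isolated, step 5) | CS(=O)(=O)O[C@@H](c1cc(OCc2ccccc2)c(OCc2ccccc2)c(OCc2ccccc2)c1)[C@@H]1Cc2c(OCc3ccccc3)cc(OCc3ccccc3)cc2O1 | intermediate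
10 | (S)-[(2S)-4,6-bis(benzyloxy)-2,3-dihydro-1-benzofuran-2-yl][3,4,5-tris(benzyloxy)phenyl]methyl 3,4,5-tris(benzyloxy)benzoate (not isolated, step 5) | O=C(O[C@@H](c1cc(OCc2ccccc2)c(OCc2ccccc2)c(OCc2ccccc2)c1)[C@@H]1Cc2c(OCc3ccccc3)cc(OCc3ccccc3)cc2O1)c1cc(OCc2ccccc2)c(OCc2ccccc2)c(OCc2ccccc2)c1 | intermediate
11 | (2R,3R)-5,7-bis(benzyloxy)-2-[3,4,5-tris(benzyloxy)phenyl]chroman-3-yl 3,4,5-tris(benzyloxy)benzoate | O=C(O[C@@H]1Cc2c(OCc3ccccc3)cc(OCc3ccccc3)cc2O[C@@H]1c1cc(OCc2ccccc2)c(OCc2ccccc2)c(OCc2ccccc2)c1)c1cc(OCc2ccccc2)c(OCc2ccccc2)c(OCc2ccccc2)c1 | intermediate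
12 | 4β-(2-ethoxyethoxy) derivative of 11 (2,3-cis, 3,4-trans) | O=C(O[C@@H]1[C@@H](OCCOCC)c2c(OCc3ccccc3)cc(OCc3ccccc3)cc2O[C@@H]1c1cc(OCc2ccccc2)c(OCc2ccccc2)c(OCc2ccccc2)c1)c1cc(OCc2ccccc2)c(OCc2ccccc2)c(OCc2ccccc2)c1 | intermediate
13 | hexadeca-O-benzylrhodisin | O=C(O[C@@H]1[C@@H](c2c(OCc9ccccc9)cc(OCc9ccccc9)c3c2O[C@H](c2cc(OCc9ccccc9)c(OCc9ccccc9)c(OCc9ccccc9)c2)[C@H](OC(=O)c2cc(OCc9ccccc9)c(OCc9ccccc9)c(OCc9ccccc9)c2)C3)c2c(OCc9ccccc9)cc(OCc9ccccc9)cc2O[C@@H]1c1cc(OCc9ccccc9)c(OCc9ccccc9)c(OCc9ccccc9)c1)c1cc(OCc9ccccc9)c(OCc9ccccc9)c(OCc9ccccc9)c1 | intermediate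
14 | rhodisin | O=C(O[C@@H]1[C@@H](c2c(O)cc(O)c3c2O[C@H](c2cc(O)c(O)c(O)c2)[C@H](OC(=O)c2cc(O)c(O)c(O)c2)C3)c2c(O)cc(O)cc2O[C@@H]1c1cc(O)c(O)c(O)c1)c1cc(O)c(O)c(O)c1 | target

**Step count**

Total steps: 8. Longest linear sequence: 7 steps (1 or 3 → 14; steps 1 and 2 run in parallel).

**Steps most likely to fail**

Step 5 (key step). What may go wrong: capture of the oxiranium ion at the benzylic carbon without later re-ionisation, or leakage to a free benzylic cation with loss of the C2 configuration or elimination to an aromatic benzofuran. Fallback, setting out from 7 and returning at 11: the gallate is no longer introduced in the ring expansion. Mesylate 9, formed as before, is solvolysed in acetic acid with Zn(OAc)2 at 50 °C (ionising solvent as the nucleophile in large excess, the classical conditions for this ring expansion) to give (2R,3R)-5,7-bis(benzyloxy)-2-[3,4,5-tris(benzyloxy)phenyl]chroman-3-yl acetate F1. Methanolysis with K2CO3 in MeOH gives 5,7,3′,4′,5′-penta-O-benzylepigallocatechin F2, and Steglich esterification with 8 (EDC, DMAP, CH2Cl2) gives 11.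

Step 4. What may go wrong: enolisation slower than reduction, so the two ketone enantiomers are reduced without equilibrating, or erosion of the syn preference. Fallback, setting out from 6 and returning at 7: the same catalyst is used in HCO2H/Et3N without DBU as a catalyst-controlled divergent reduction of the racemate. The (S)-ketone gives 7 and the (R)-ketone gives the anti epimer (S)-[(2R)-4,6-bis(benzyloxy)-2,3-dihydro-1-benzofuran-2-yl][3,4,5-tris(benzyloxy)phenyl]methanol F3; the two diastereomers are separated by chromatography. F3 is oxidised with Dess–Martin periodinane to [(2R)-4,6-bis(benzyloxy)-2,3-dihydro-1-benzofuran-2-yl][3,4,5-tris(benzyloxy)phenyl]methanone F4, which DBU racemises back to 6 for another cycle.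

Step 7. What may go wrong: self-condensation of the electrophile and further alkylation of the dimer (oligomerisation), or competing attack at C6. Fallback, setting out from 11 and returning at 14: a bromine cap on the electrophilic half. NBS in CH2Cl2 at −78 °C brominates C8 of 11 to give 8-bromo-octa-O-benzyl-epigallocatechin gallate F5. DDQ with 2-ethoxyethanol gives its 4β-(2-ethoxyethoxy) derivative F6, which can no longer act as a nucleophile at C8. TMSOTf-mediated coupling with 11 gives 8-bromo-hexadeca-O-benzylrhodisin F7. Hydrogenolysis over Pd(OH)2/C with Et3N removes the bromine together with all benzyl groups and gives 14.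

**Further compounds**

F1 | step 5 | (2R,3R)-5,7-bis(benzyloxy)-2-[3,4,5-tris(benzyloxy)phenyl]chroman-3-yl acetate | CC(=O)O[C@@H]1Cc2c(OCc3ccccc3)cc(OCc3ccccc3)cc2O[C@@H]1c1cc(OCc2ccccc2)c(OCc2ccccc2)c(OCc2ccccc2)c1
F2 | step 5 | 5,7,3′,4′,5′-penta-O-benzylepigallocatechin | O[C@@H]1Cc2c(OCc3ccccc3)cc(OCc3ccccc3)cc2O[C@@H]1c1cc(OCc2ccccc2)c(OCc2ccccc2)c(OCc2ccccc2)c1
F3 | step 4 | (S)-[(2R)-4,6-bis(benzyloxy)-2,3-dihydro-1-benzofuran-2-yl][3,4,5-tris(benzyloxy)phenyl]methanol | O[C@@H](c1cc(OCc2ccccc2)c(OCc2ccccc2)c(OCc2ccccc2)c1)[C@H]1Cc2c(OCc3ccccc3)cc(OCc3ccccc3)cc2O1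
F4 | step 4 | [(2R)-4,6-bis(benzyloxy)-2,3-dihydro-1-benzofuran-2-yl][3,4,5-tris(benzyloxy)phenyl]methanone | O=C(c1cc(OCc2ccccc2)c(OCc2ccccc2)c(OCc2ccccc2)c1)[C@H]1Cc2c(OCc3ccccc3)cc(OCc3ccccc3)cc2O1
F5 | step 7 | 8-bromo-octa-O-benzyl-epigallocatechin gallate | O=C(O[C@@H]1Cc2c(OCc3ccccc3)cc(OCc3ccccc3)c(Br)c2O[C@@H]1c1cc(OCc2ccccc2)c(OCc2ccccc2)c(OCc2ccccc2)c1)c1cc(OCc2ccccc2)c(OCc2ccccc2)c(OCc2ccccc2)c1
F6 | step 7 | 8-bromo-4β-(2-ethoxyethoxy)-octa-O-benzyl-epigallocatechin gallate | O=C(O[C@@H]1[C@@H](OCCOCC)c2c(OCc3ccccc3)cc(OCc3ccccc3)c(Br)c2O[C@@H]1c1cc(OCc2ccccc2)c(OCc2ccccc2)c(OCc2ccccc2)c1)c1cc(OCc2ccccc2)c(OCc2ccccc2)c(OCc2ccccc2)c1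
F7 | step 7 | 8-bromo-hexadeca-O-benzylrhodisin (bromine on C8 of the upper unit) | O=C(O[C@@H]1[C@@H](c2c(OCc9ccccc9)cc(OCc9ccccc9)c3c2O[C@H](c2cc(OCc9ccccc9)c(OCc9ccccc9)c(OCc9ccccc9)c2)[C@H](OC(=O)c2cc(OCc9ccccc9)c(OCc9ccccc9)c(OCc9ccccc9)c2)C3)c2c(OCc9ccccc9)cc(OCc9ccccc9)c(Br)c2O[C@@H]1c1cc(OCc9ccccc9)c(OCc9ccccc9)c(OCc9ccccc9)c1)c1cc(OCc9ccccc9)c(OCc9ccccc9)c(OCc9ccccc9)c1
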